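(Readings and results are calculated for an exercise; scatter was added.)

- A one-step picture, substrate straight to target, gives a target that only climbs, but the north-west run read 13.6 % at 50.0 min and 13.9 % at 60.0 min, with substrate still falling, so target was being lost as well. I counted half-lives instead.

| flask | substrate | first nucleophile | second nucleophile | remark | time |
|---|---|---|---|---|---|
| north-west | 21 mM | 16 mM | 30 mM | run made earlier |  |
| south | 42 mM | 16 mM | 30 mM | run made earlier |  |
| south-east | 90 mM | 16 mM | 30 mM | run made earlier |  |
| Friday's | 20 mM | 16.0 mM | 30.0 mM |  | 1.5 h |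
| Saturday's | 40 mM | 16.0 mM | 30.0 mM |  | 1.5 h |
| Monday's | 80 mM | 16.0 mM | 30.0 mM |  | 1.5 h |

| run | time / min | target / % | substrate / % |
|---|---|---|---|
| north-west | 6.00 | 3.8 | 89.7 |
| north-west | 15.0 | 8.8 | 75.9 |
| north-west | 30.0 | 12.8 | 58.8 |
| north-west | 50.0 | 13.6 | 40.3 |
| north-west | 60.0 | 13.9 | 33.5 |
| south | 12.0 | 6.3 | 80.9 |
| south | 25.0 | 11.5 | 64.6 |
| south | 40.0 | 13.3 | 49.1 |
| south | 50.0 | 12.6 | 41.2 |
| south | 60.0 | 12.3 | 34.2 |
| south-east | 12.0 | 7.1 | 80.6 |
| south-east | 25.0 | 10.6 | 63.7 |
| south-east | 40.0 | 10.0 | 48.7 |
| south-east | 50.0 | 8.9 | 41.1 |
| south-east | 60.0 | 6.7 | 34.1 |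

(scatter of a reading: 0.5 percentage points)

- "hardly changes" means that all values lie within two and a half points (for a concentration: within two and a half percent of the largest)

1. [target] at the end for Friday's, Saturday's, Monday's, in this order
2. how that number moves from the first to the last of them (hardly changes / falls, then rises / rises all the way / rises, then falls / falls all the way)

- The substrate read 33.5 %, 34.2 % and 34.1 % at 60.0 min in the north-west, south and south-east runs, so its loss ignored the charge, and its half-life came to 38.0 min.
- My first way to target's own half-life assumed that each lost substrate takes one nucleophile of either kind. The pool, a shared limiting reagent, is then c(first nucleophile) + c(second nucleophile) = 46.0 mM.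
- The south-east run had lost 46.2 mM by 40.0 min, about that pool. I took its later target as unfed: 10.0 % fell to 6.7 % by 60.0 min, a half-life of 34.6 min.
- My second way used another flask. Target took 36.9 % of the substrate lost at the first north-west reading, and near 50.0 min it had levelled, so making and losing roughly balanced, which gave 34.8 min.
- The two agreed, so I kept their mean, 34.7 min, as the target half-life, the time in which target halves once nothing feeds it.
- For Friday's I ran two first-order steps in a chain and got 2.17 mM.
- Saturday's loses 32.2 mM of substrate, under the pool, but the south run read 12.3 % at 60.0 min against 13.9 % in the north-west run, so I scaled Friday's by the charge and by that ratio of readings to 3.84 mM.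
- Monday's reaches the pool at 46.9 min. I started from the south-east level of 10.0 % of the charge and counted 1.24 target half-lives, which left 3.39 mM.
- The forecast gave 2.4 mM, 4 mM and 3.4 mM, rises, then falls, reading the richer flasks as “the first nucleophile running out”. I counted both nucleophiles. Its Friday's stood above mine and so did its Saturday's.

    substrate → intermediate (k = 3.00 × 10⁻⁴ s⁻¹)
    first nucleophile + intermediate → target (k = 8.40 M⁻¹ s⁻¹)
    second nucleophile + intermediate → other capture product (k = 5.80 M⁻¹ s⁻¹)
    target → over-reaction product (k = 3.70 × 10⁻⁴ s⁻¹)

- The flasks gave 2.19 mM, 3.98 mM and 3.35 mM, rises, then falls. In Monday's at 0.750 h the first nucleophile stood at 1.88 % and the second at 6.44 % of own charge, with target at 11.0 % of the substrate charged. Counted with the half-life I had read from the runs, the time left was 1.30 target half-lives, which made my estimate 4.46 %, and Monday's target stood at 4.18 % at 1.50 h.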